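**Retrosynthetic overview**
- Target 20 comes from ring alcohol 17 by Steglich acylation with acetyl-protected vanillic acid 18 and selective removal of the aryl acetate; the ester is installed only after ring closure.
- The only ring formed, the cyclodecadiene, is closed at C7–C8 by a one-pot 9-BBN hydroboration / intramolecular B-alkyl Suzuki–Miyaura coupling of the acyclic iodo-triene 14.
- Enabling feature: C7 is the methyl-bearing sp2 carbon of the (Z)-C6=C7 olefin, and the C8H2–C9H2 bridge ends at the isopropyl-bearing stereocentre C10. C7 therefore maps onto a (Z)-alkenyl iodide and C8–C9 onto a vinyl group, and the two Z olefins (C2=C3, C6=C7) fold the chain for closure.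
- That vinyl group and both stereocentres (C1, C10) arise together from one catalyst-controlled, anti-selective γ-isopropyl-allylboration of (Z)-enal 9 (C1–C10 bond).
- Enal 9 comes from neryl acetate 1 (Z geometry of C2=C3 bought in) by selective ozonolysis and a Z-selective α-iodo-Wittig olefination.

Key step: step 8

**Remarks**
- Ring numbering used throughout: C1 = ester-bearing carbon, C2=C3(CH3), C4, C5, C6=C7(CH3), C8, C9, C10 = isopropyl-bearing carbon. The target is (1R,2Z,6Z,10S), with both ring olefins cis within the ring.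
- Assumption: the known Re-face preference of (R)-TRIP with aryl and alkenyl aldehydes is taken to carry over to enal 9 in step 6; should the opposite sense be found, (S)-TRIP is used and nothing else changes.
- Acid 18 is taken as a purchasable compound.

**Route**

Step 1
Reactants: 1 neryl acetate
Product: 2 (2Z)-3-methyl-6-oxohex-2-en-1-yl acetate
Conditions: O3 (1.0 equiv), CH2Cl2/pyridine, −78 °C; then Me2S, −78 °C → rt
Reagents that add atoms: ozone, O=[O+][O-]
Why: Chemoselective ozonolysis: the isopropylidene olefin is the electron-rich one, whereas the C2=C3 olefin is deactivated by the allylic acetate, so one equivalent of ozone should cleave only the former and leave the Z olefin untouched.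

Step 2
Reactants: 2 (2Z)-3-methyl-6-oxohex-2-en-1-yl acetate; 3 ethyltriphenylphosphonium iodide
Product: 7 (2Z,6Z)-7-iodo-3-methylocta-2,6-dien-1-yl acetate, via ethylidene(triphenyl)phosphorane 4 (not isolated), via (1-iodoethyl)triphenylphosphonium iodide 5 (not isolated), via (1-iodoethylidene)triphenylphosphorane 6 (not isolated)
Conditions: 3, n-BuLi, THF, 0 °C; I2, THF, −78 °C; NaN(SiMe3)2, −78 → −20 °C; then 2, −78 → −20 °C
Reagents that add atoms: iodine, II
Why: Stork–Zhao-type Wittig olefination with the unstabilised α-iodo ylide; under kinetic control it is known to place iodine cis to the chain with aliphatic aldehydes, giving the (Z)-2-iodoalk-2-ene, and the aldehyde reacts far faster than the acetate.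

Step 3
Reactants: 7 (2Z,6Z)-7-iodo-3-methylocta-2,6-dien-1-yl acetate
Product: 8 (2Z,6Z)-7-iodo-3-methylocta-2,6-dien-1-ol
Conditions: K2CO3, MeOH, 0 °C → rt
Reagents that add atoms: none
Why: Base-catalysed transesterification (methanolysis) of a primary acetate; the alkenyl iodide and both olefins are inert.

Step 4
Reactants: 8 (2Z,6Z)-7-iodo-3-methylocta-2,6-dien-1-ol
Product: 9 (2Z,6Z)-7-iodo-3-methylocta-2,6-dienal
Conditions: MnO2 (activated, excess), CH2Cl2, rt
Reagents that add atoms: none
Why: Allylic alcohol oxidation with MnO2 under neutral heterogeneous conditions, which should preserve the Z geometry of the enal (no acid or base to isomerise it to the E enal).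

Step 5
Reactants: 10 4-methylpent-1-en-3-ol (racemic); 11 bis(pinacolato)diboron
Product: 12 4,4,5,5-tetramethyl-2-[(2E)-4-methylpent-2-en-1-yl]-1,3,2-dioxaborolane
Conditions: Pd(MeCN)4(BF4)2 (5 mol %), DMSO/MeOH (1:1), 40 °C
Reagents that add atoms: none
Why: Palladium-catalysed allylic C–OH borylation through a π-allylpalladium intermediate; boron is delivered to the less hindered terminus and the syn-π-allyl gives the linear (E)-allylboronate, so the stereocentre of racemic 10 is erased.

Step 6
Reactants: 9 (2Z,6Z)-7-iodo-3-methylocta-2,6-dienal; 12 4,4,5,5-tetramethyl-2-[(2E)-4-methylpent-2-en-1-yl]-1,3,2-dioxaborolane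
Product: 13 (3R,4R,5Z,9Z)-10-iodo-6-methyl-3-(propan-2-yl)undeca-1,5,9-trien-4-ol
Conditions: (R)-TRIP [(R)-3,3'-bis(2,4,6-triisopropylphenyl)-1,1'-binaphthyl-2,2'-diyl hydrogen phosphate] (5 mol %), 4 Å MS, toluene, −30 °C; aqueous NaHCO3 work-up
Reagents that add atoms: none
Why: Chiral phosphoric acid-catalysed allylboration through a closed chair (Zimmerman–Traxler) transition state; the (E)-γ-isopropyl group sits equatorial and gives the anti pair, while the catalyst directs addition to the Re face of the aldehyde, setting C4 as R and hence C3 as R (these become ring C1 and C10).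

Step 7
Reactants: 13 (3R,4R,5Z,9Z)-10-iodo-6-methyl-3-(propan-2-yl)undeca-1,5,9-trien-4-ol
Product: 14 triethyl{[(3R,4R,5Z,9Z)-10-iodo-6-methyl-3-(propan-2-yl)undeca-1,5,9-trien-4-yl]oxy}silane
Conditions: TESCl, imidazole, DMAP (cat.), DMF, 0 °C → rt
Reagents that add atoms: chlorotriethylsilane, CC[Si](Cl)(CC)CC
Why: Standard O-silylation; the silyl ether keeps the allylic oxygen inert towards zerovalent palladium and 9-BBN in the next step, which an allylic ester would not guarantee.

Step 8
Reactants: 14 triethyl{[(3R,4R,5Z,9Z)-10-iodo-6-methyl-3-(propan-2-yl)undeca-1,5,9-trien-4-yl]oxy}silane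
Product: 16 triethyl{[(1R,2Z,6Z,10S)-3,7-dimethyl-10-(propan-2-yl)cyclodeca-2,6-dien-1-yl]oxy}silane, via B-alkyl-9-BBN adduct 15 (not isolated)
Conditions: 9-BBN (0.5 M in THF), THF, 0 °C → rt; then slow addition (syringe pump) to PdCl2(dppf) (15 mol %), AsPh3 (30 mol %), Cs2CO3, DMF/THF/H2O, 50 °C, about 2 mM
Reagents that add atoms: none
Why: 9-BBN adds anti-Markovnikov and chemoselectively to the only monosubstituted olefin (the two trisubstituted olefins, one of them an iodoalkene, are too hindered and electron-poor) to give primary alkylborane 15; zerovalent palladium then inserts into the alkenyl C–I bond with retention, the hydroxide-activated borane transmetalates intramolecularly to an eleven-membered palladacycle, and reductive elimination forms C7–C8. The closest known reaction type is the intramolecular B-alkyl Suzuki–Miyaura macrocyclisation of ω-(9-BBN-alkyl) alkenyl iodides, together with B-alkyl Suzuki fragment couplings of (Z)-2-iodoalk-2-enes that deliver (Z)-trisubstituted olefins. The ten-membered ring is closed head-to-tail by C(sp2)–C(sp3) cross-coupling (reductive elimination from the palladacycle, not a cycloaddition), with the new bond in the ring and both olefins endocyclic. No stereocentre is created: C1 and C10 are carried unchanged (the C10 descriptor changes from R to S only because vinyl becomes CH2CH2), and the C6=C7 geometry follows from stereoretentive oxidative addition and reductive elimination of the (Z)-iodide. The step needs ring closure to outrun oligomerisation, protodeboronation and β-hydride elimination; slow addition at high dilution, the large-bite-angle dppf ligand, and the two Z olefins, which fold the chain and place the C–Pd bond on the inner face of the turn next to C8, are meant to secure this. Holding the temperature at 50 °C should avoid Cope rearrangement of the cyclodeca-1,5-diene.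

Step 9
Reactants: 16 triethyl{[(1R,2Z,6Z,10S)-3,7-dimethyl-10-(propan-2-yl)cyclodeca-2,6-dien-1-yl]oxy}silane
Product: 17 (1R,2Z,6Z,10S)-3,7-dimethyl-10-(propan-2-yl)cyclodeca-2,6-dien-1-ol
Conditions: Bu4NF, THF, 0 °C → rt
Reagents that add atoms: none
Why: Fluoride-mediated desilylation under non-acidic conditions, which avoids acid-induced transannular cyclisation of the cyclodecadiene.

Step 10
Reactants: 17 (1R,2Z,6Z,10S)-3,7-dimethyl-10-(propan-2-yl)cyclodeca-2,6-dien-1-ol; 18 4-(acetyloxy)-3-methoxybenzoic acid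
Product: 19 (1R,2Z,6Z,10S)-3,7-dimethyl-10-(propan-2-yl)cyclodeca-2,6-dien-1-yl 4-(acetyloxy)-3-methoxybenzoate
Conditions: DCC, DMAP, CH2Cl2, 0 °C → rt
Reagents that add atoms: none
Why: Steglich esterification; acyl transfer to oxygen leaves the C1–O bond intact, so C1 keeps its configuration, and the acetate blocks the phenol against self-acylation.

Step 11
Reactants: 19 (1R,2Z,6Z,10S)-3,7-dimethyl-10-(propan-2-yl)cyclodeca-2,6-dien-1-yl 4-(acetyloxy)-3-methoxybenzoate
Product: 20 (1R,2Z,6Z,10S)-3,7-dimethyl-10-(propan-2-yl)cyclodeca-2,6-dien-1-yl 4-hydroxy-3-methoxybenzoate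
Conditions: pyrrolidine, CH2Cl2, 0 °C
Reagents that add atoms: none
Why: Chemoselective aminolysis of the aryl acetate; phenoxide is a far better leaving group than the hindered secondary alkoxide, so the benzoate ester should survive, and the conditions are non-acidic.

**Compound list**
1 | neryl acetate, (2Z)-3,7-dimethylocta-2,6-dien-1-yl acetate | CC(=O)OC/C=C(/C)CCC=C(C)C | starting material
2 | (2Z)-3-methyl-6-oxohex-2-en-1-yl acetate | CC(=O)OC/C=C(/C)CCC=O | intermediate
3 | ethyltriphenylphosphonium iodide | CC[P+](c1ccccc1)(c1ccccc1)c1ccccc1.[I-] | starting material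
4 | ethylidene(triphenyl)phosphorane | CC=P(c1ccccc1)(c1ccccc1)c1ccccc1 | intermediate
5 | (1-iodoethyl)triphenylphosphonium iodide | CC(I)[P+](c1ccccc1)(c1ccccc1)c1ccccc1.[I-] | intermediate
6 | (1-iodoethylidene)triphenylphosphorane | CC(I)=P(c1ccccc1)(c1ccccc1)c1ccccc1 | intermediate
7 | (2Z,6Z)-7-iodo-3-methylocta-2,6-dien-1-yl acetate | CC(=O)OC/C=C(/C)CC/C=C(/C)I | intermediate
8 | (2Z,6Z)-7-iodo-3-methylocta-2,6-dien-1-ol | OC/C=C(/C)CC/C=C(/C)I | intermediate
9 | (2Z,6Z)-7-iodo-3-methylocta-2,6-dienal | O=C/C=C(/C)CC/C=C(/C)I | intermediate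
10 | 4-methylpent-1-en-3-ol (racemic) | C=CC(O)C(C)C | starting material
11 | bis(pinacolato)diboron, 4,4,4',4',5,5,5',5'-octamethyl-2,2'-bi(1,3,2-dioxaborolane) | CC1(C)OB(OC1(C)C)B1OC(C)(C)C(C)(C)O1 | starting material
12 | 4,4,5,5-tetramethyl-2-[(2E)-4-methylpent-2-en-1-yl]-1,3,2-dioxaborolane | CC(C)/C=C/CB1OC(C)(C)C(C)(C)O1 | intermediate
13 | (3R,4R,5Z,9Z)-10-iodo-6-methyl-3-(propan-2-yl)undeca-1,5,9-trien-4-ol | O[C@@H](/C=C(/C)CC/C=C(/C)I)[C@@H](C=C)C(C)C | intermediate
14 | triethyl{[(3R,4R,5Z,9Z)-10-iodo-6-methyl-3-(propan-2-yl)undeca-1,5,9-trien-4-yl]oxy}silane | CC[Si](CC)(CC)O[C@@H](/C=C(/C)CC/C=C(/C)I)[C@@H](C=C)C(C)C | intermediate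
15 | 9-[(3S,4R,5Z,9Z)-10-iodo-6-methyl-3-(propan-2-yl)-4-[(triethylsilyl)oxy]undeca-5,9-dien-1-yl]-9-borabicyclo[3.3.1]nonane | CC[Si](CC)(CC)O[C@@H](/C=C(/C)CC/C=C(/C)I)[C@@H](CCB1C2CCCC1CCC2)C(C)C | intermediate
16 | triethyl{[(1R,2Z,6Z,10S)-3,7-dimethyl-10-(propan-2-yl)cyclodeca-2,6-dien-1-yl]oxy}silane | CC[Si](CC)(CC)O[C@H]1/C=C(/C)CC/C=C(/C)CC[C@H]1C(C)C | intermediate
17 | (1R,2Z,6Z,10S)-3,7-dimethyl-10-(propan-2-yl)cyclodeca-2,6-dien-1-ol | O[C@H]1/C=C(/C)CC/C=C(/C)CC[C@H]1C(C)C | intermediate
18 | 4-(acetyloxy)-3-methoxybenzoic acid | COc1cc(C(=O)O)ccc1OC(C)=O | starting material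
19 | (1R,2Z,6Z,10S)-3,7-dimethyl-10-(propan-2-yl)cyclodeca-2,6-dien-1-yl 4-(acetyloxy)-3-methoxybenzoate | COc1cc(C(=O)O[C@H]2/C=C(/C)CC/C=C(/C)CC[C@H]2C(C)C)ccc1OC(C)=O | intermediate
20 | (1R,2Z,6Z,10S)-3,7-dimethyl-10-(propan-2-yl)cyclodeca-2,6-dien-1-yl 4-hydroxy-3-methoxybenzoate | COc1cc(C(=O)O[C@H]2/C=C(/C)CC/C=C(/C)CC[C@H]2C(C)C)ccc1O | target

**Step count**
Total steps: 11. Longest linear sequence: 10 (steps 1–4 and 6–11); step 5 is a one-step side branch.

**Steps most likely to fail**

1. Step 8. Intermolecular coupling to oligomers, protodeboronation or β-hydride elimination may outrun closure of the medium ring. The fallback closes the ring at C8=C9 by olefin metathesis instead and sets out from 14. Stille coupling with tributyl(vinyl)stannane (Pd(PPh3)4, CuI, DMF, rt) should give, with retention, the tetraene triethyl{[(3R,4R,5Z,9Z)-6,10-dimethyl-3-(propan-2-yl)dodeca-1,5,9,11-tetraen-4-yl]oxy}silane F1. Ring-closing metathesis of its two vinyl groups (second-generation Grubbs catalyst, toluene, high dilution, 60 °C) should give the cyclic triene triethyl{[(1R,2Z,6Z,8Z,10R)-3,7-dimethyl-10-(propan-2-yl)cyclodeca-2,6,8-trien-1-yl]oxy}silane F2. Diimide (2-nitrobenzenesulfonyl hydrazide, Et3N, CH2Cl2, rt) should then saturate only the disubstituted C8=C9 olefin, and the route is rejoined at 16.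

2. Step 2. Decomposition of the α-iodo ylide and incomplete kinetic control may give low conversion and erosion of the Z geometry. The fallback builds the haloalkene by cross-coupling and sets out from 2. Ramirez dibromo-olefination (CBr4, PPh3, Et3N, CH2Cl2, 0 °C) should give (2Z)-7,7-dibromo-3-methylhepta-2,6-dien-1-yl acetate F3. A trans-selective Negishi mono-methylation (MeZnCl, PdCl2(DPEphos) cat., THF, 0 °C → rt) should replace the bromine trans to the chain and give (2Z,6Z)-7-bromo-3-methylocta-2,6-dien-1-yl acetate F4. A copper-catalysed alkenyl Finkelstein exchange (CuI cat., NaI, trans-N,N'-dimethylcyclohexane-1,2-diamine, dioxane, 110 °C) proceeds with retention, and the route is rejoined at 7.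

3. Step 6. Catalyst control of the aldehyde face may be insufficient, or the reaction slow, with the bulky γ-isopropyl boronate. The fallback uses auxiliary-controlled aldol chemistry and sets out from 9. A magnesium halide-catalysed Evans anti-aldol reaction with commercial (4R)-4-benzyl-3-(3-methylbutanoyl)-1,3-oxazolidin-2-one (MgCl2 cat., Et3N, TMSCl, EtOAc, rt) should give (4R)-4-benzyl-3-[(2S,3S,4Z,8Z)-9-iodo-5-methyl-2-(propan-2-yl)-3-[(trimethylsilyl)oxy]deca-4,8-dienoyl]-1,3-oxazolidin-2-one F5; the auxiliary enantiomer is chosen on the chelated-enolate model. Methanolysis (MeOH, cat. CF3CO2H) should give (4R)-4-benzyl-3-[(2S,3S,4Z,8Z)-3-hydroxy-9-iodo-5-methyl-2-(propan-2-yl)deca-4,8-dienoyl]-1,3-oxazolidin-2-one F6. Silylation (TESCl, imidazole, DMF) should give (4R)-4-benzyl-3-[(2S,3S,4Z,8Z)-9-iodo-5-methyl-2-(propan-2-yl)-3-[(triethylsilyl)oxy]deca-4,8-dienoyl]-1,3-oxazolidin-2-one F7. Reductive removal of the auxiliary (LiBH4, THF/MeOH, 0 °C) should give (2R,3S,4Z,8Z)-9-iodo-5-methyl-2-(propan-2-yl)-3-[(triethylsilyl)oxy]deca-4,8-dien-1-ol F8. Dess–Martin oxidation (NaHCO3, CH2Cl2) should give (2S,3S,4Z,8Z)-9-iodo-5-methyl-2-(propan-2-yl)-3-[(triethylsilyl)oxy]deca-4,8-dienal F9. Wittig methylenation (Ph3P=CH2, THF, −78 → 0 °C) turns the former acyl carbon into the vinyl group, and the route is rejoined at 14.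

**Further compounds**
F1 | step 8 | triethyl{[(3R,4R,5Z,9Z)-6,10-dimethyl-3-(propan-2-yl)dodeca-1,5,9,11-tetraen-4-yl]oxy}silane | CC[Si](CC)(CC)O[C@@H](/C=C(/C)CC/C=C(/C)C=C)[C@@H](C=C)C(C)C
F2 | step 8 | triethyl{[(1R,2Z,6Z,8Z,10R)-3,7-dimethyl-10-(propan-2-yl)cyclodeca-2,6,8-trien-1-yl]oxy}silane | CC[Si](CC)(CC)O[C@H]1/C=C(/C)CC/C=C(/C)\C=C/[C@H]1C(C)C
F3 | step 2 | (2Z)-7,7-dibromo-3-methylhepta-2,6-dien-1-yl acetate | CC(=O)OC/C=C(/C)CCC=C(Br)Br
F4 | step 2 | (2Z,6Z)-7-bromo-3-methylocta-2,6-dien-1-yl acetate | CC(=O)OC/C=C(/C)CC/C=C(/C)Br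
F5 | step 6 | (4R)-4-benzyl-3-[(2S,3S,4Z,8Z)-9-iodo-5-methyl-2-(propan-2-yl)-3-[(trimethylsilyl)oxy]deca-4,8-dienoyl]-1,3-oxazolidin-2-one | C[Si](C)(C)O[C@@H](/C=C(/C)CC/C=C(/C)I)[C@@H](C(=O)N1[C@H](Cc2ccccc2)COC1=O)C(C)C
F6 | step 6 | (4R)-4-benzyl-3-[(2S,3S,4Z,8Z)-3-hydroxy-9-iodo-5-methyl-2-(propan-2-yl)deca-4,8-dienoyl]-1,3-oxazolidin-2-one | O[C@@H](/C=C(/C)CC/C=C(/C)I)[C@@H](C(=O)N1[C@H](Cc2ccccc2)COC1=O)C(C)C
F7 | step 6 | (4R)-4-benzyl-3-[(2S,3S,4Z,8Z)-9-iodo-5-methyl-2-(propan-2-yl)-3-[(triethylsilyl)oxy]deca-4,8-dienoyl]-1,3-oxazolidin-2-one | CC[Si](CC)(CC)O[C@@H](/C=C(/C)CC/C=C(/C)I)[C@@H](C(=O)N1[C@H](Cc2ccccc2)COC1=O)C(C)C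
F8 | step 6 | (2R,3S,4Z,8Z)-9-iodo-5-methyl-2-(propan-2-yl)-3-[(triethylsilyl)oxy]deca-4,8-dien-1-ol | CC[Si](CC)(CC)O[C@@H](/C=C(/C)CC/C=C(/C)I)[C@@H](CO)C(C)C
F9 | step 6 | (2S,3S,4Z,8Z)-9-iodo-5-methyl-2-(propan-2-yl)-3-[(triethylsilyl)oxy]deca-4,8-dienal | CC[Si](CC)(CC)O[C@@H](/C=C(/C)CC/C=C(/C)I)[C@@H](C=O)C(C)C
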